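## Retrosynthetic overview

- The isoflavone is cut last: pyranone ring C (O1–C2 and C2–C3) comes from a 2,4,6-trioxygenated deoxybenzoin and a one-carbon formamide acetal. The deoxybenzoin C(=O)–aryl bond comes from an arylacetaldehyde and metalated tris-MOM-phloroglucinol (ring A).
- The strategy rests on dihydrofuran ring D. Its two aryl bonds, C7a–O1 and C3a–C3, sit on adjacent carbons of ring B, and the next carbon, C7, carries the carbon arm that becomes isoflavone C3. This is the ipso/ortho pattern of a Catellani annulation with the blocking group already in place.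
- Key disconnection: both bonds are cut at once, to methyl 2-(2-iodo-4,5-dimethoxyphenyl)acetate and the silylated (R)-epoxide of 2-methylbut-3-en-2-ol. The epoxide supplies C3, C2, O1 and the only stereocentre.
- The iodide comes from homoveratric acid (esterification, iodination). The epoxide comes from the chiral-pool ester methyl (R)-2,2-dimethyl-1,3-dioxolane-4-carboxylate (Grignard addition, silylation, ketal hydrolysis, tosylate closure).
- Ring order: rings A and B are bought, ring D is formed in the key step, ring C is formed last together with global deprotection.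

Key step: step 7

Assumption: methyl (4R)-2,2-dimethyl-1,3-dioxolane-4-carboxylate (the acetonide of methyl D-glycerate) is taken as the commercial chiral-pool source of the stereocentre. The configuration of the transient benzylic carbinol and the alkene geometry of the enaminone are left open because both are erased later.

## Route

Step 1
Reactants: 1 homoveratric acid [2-(3,4-dimethoxyphenyl)acetic acid]
Product: 2 methyl 2-(3,4-dimethoxyphenyl)acetate
Conditions: MeOH, H2SO4 (cat.), reflux
Reagents that add atoms: methanol, CO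
Why: Fischer esterification of an unhindered arylacetic acid in excess methanol should run to completion and touches nothing else in the molecule.

Step 2
Reactants: 2 methyl 2-(3,4-dimethoxyphenyl)acetate
Product: 3 methyl 2-(2-iodo-4,5-dimethoxyphenyl)acetate
Conditions: NIS (1.1 equiv), CF3CO2H (0.3 equiv), MeCN, rt, dark
Reagents that add atoms: N-iodosuccinimide, O=C1CCC(=O)N1I
Why: Electrophilic aromatic iodination of the veratrole ring should go to the carbon para to the 3-methoxy group and ortho to the acetate arm, the most activated and least crowded position, which is the usual regiochemistry for halogenation of homoveratric derivatives.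

Step 3
Reactants: 4 methyl (4R)-2,2-dimethyl-1,3-dioxolane-4-carboxylate
Product: 5 2-[(4R)-2,2-dimethyl-1,3-dioxolan-4-yl]propan-2-ol
Conditions: MeMgBr (3 equiv), THF, −20 °C → rt; aq. NH4Cl
Reagents that add atoms: methylmagnesium bromide, C[Mg]Br
Why: Double Grignard addition to the ester gives the tertiary carbinol, and the stereocentre, which comes from the chiral pool, should keep its R configuration because carbonyl addition at low temperature is faster than enolisation.

Step 4
Reactants: 5 2-[(4R)-2,2-dimethyl-1,3-dioxolan-4-yl]propan-2-ol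
Product: 6 tert-butyl({2-[(4R)-2,2-dimethyl-1,3-dioxolan-4-yl]propan-2-yl}oxy)dimethylsilane
Conditions: TBSOTf (1.5 equiv), 2,6-lutidine (2.5 equiv), CH2Cl2, −78 → 0 °C
Reagents that add atoms: tert-butyldimethylsilyl trifluoromethanesulfonate, CC(C)(C)[Si](C)(C)OS(=O)(=O)C(F)(F)F
Why: O-Silylation with a silyl triflate and a hindered pyridine base is the standard protection of a tertiary alcohol, and at low temperature the isopropylidene ketal should be left alone.

Step 5
Reactants: 6 tert-butyl({2-[(4R)-2,2-dimethyl-1,3-dioxolan-4-yl]propan-2-yl}oxy)dimethylsilane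
Product: 7 (2R)-3-[(tert-butyldimethylsilyl)oxy]-3-methylbutane-1,2-diol
Conditions: AcOH/H2O (4:1), 40 °C
Reagents that add atoms: none
Why: Acid-catalysed ketal hydrolysis frees the terminal diol, while the hindered tertiary silyl ether is far less labile in aqueous acetic acid and should stay in place, and the stereocentre is not involved.

Step 6
Reactants: 7 (2R)-3-[(tert-butyldimethylsilyl)oxy]-3-methylbutane-1,2-diol
Product: 9 tert-butyldimethyl({2-[(2R)-oxiran-2-yl]propan-2-yl}oxy)silane, via primary monotosylate 8 (not isolated)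
Conditions: TsCl (1.05 equiv), Et3N, Bu2SnO (2 mol %), CH2Cl2, 0 °C → rt; then K2CO3, MeOH, 0 °C
Reagents that add atoms: none
Why: Tin-acetal-catalysed sulfonylation picks the primary hydroxyl over the neopentyl-like secondary one, and carbonate then triggers an intramolecular Williamson (3-exo-tet) closure in which the secondary oxygen displaces the primary tosylate, so the C–O bond of the stereocentre is untouched and R is retained.

Step 7
Reactants: 3 methyl 2-(2-iodo-4,5-dimethoxyphenyl)acetate; 9 tert-butyldimethyl({2-[(2R)-oxiran-2-yl]propan-2-yl}oxy)silane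
Product: 10 methyl 2-[(2R)-2-{2-[(tert-butyldimethylsilyl)oxy]propan-2-yl}-4,5-dimethoxy-2,3-dihydro-1-benzofuran-7-yl]acetate
Conditions: Pd(OAc)2 (10 mol %), XPhos (20 mol %), potassium 5-norbornene-2-carboxylate (0.5 equiv), K2CO3 (2 equiv), 9 (2 equiv), NMP, 70 °C
Reagents that add atoms: none
Why: This is a Catellani-type palladium/norbornene annulation of an ortho-substituted aryl iodide with a terminal epoxide, a known way to 2-substituted 2,3-dihydrobenzofurans. Oxidative addition of the C–I bond of 3 to zerovalent palladium, norbornene insertion and carboxylate-assisted palladation of the only free ortho C–H give the five-membered aryl norbornyl palladacycle, which opens 9 by backside attack at its CH2 carbon and forms the aryl–CH2 bond by reductive elimination from tetravalent palladium. With both ortho positions filled, norbornene leaves by β-carbon elimination, and the pendant secondary alkoxide closes the dihydrofuran ring by C(aryl)–O reductive elimination from a six-membered oxapalladacycle at the former iodide carbon, a formal [3+2] annulation that makes C3a–C3 and C7a–O1. No stereocentre is created: the C–O bond at C2 of the epoxide is never broken, so the R configuration of 9 is carried into 10 unchanged. Site selectivity is fixed by the substrate, since 3 has a single ortho C–H (its flanking methoxy group is the steric cost), the CH2CO2Me arm on the other ortho carbon is the blocking group that forces norbornene extrusion, and the quaternary carbon beside the epoxide methine leaves only the terminal carbon open to attack.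

Step 8
Reactants: 10 methyl 2-[(2R)-2-{2-[(tert-butyldimethylsilyl)oxy]propan-2-yl}-4,5-dimethoxy-2,3-dihydro-1-benzofuran-7-yl]acetate
Product: 11 2-[(2R)-2-{2-[(tert-butyldimethylsilyl)oxy]propan-2-yl}-4,5-dimethoxy-2,3-dihydro-1-benzofuran-7-yl]acetaldehyde
Conditions: i-Bu2AlH (1.1 equiv), toluene, −78 °C; MeOH, then aq. potassium sodium tartrate
Reagents that add atoms: none
Why: Partial reduction of a methyl ester with one equivalent of i-Bu2AlH at −78 °C stops at the aluminium hemiacetal, which releases the arylacetaldehyde only on work-up, and the silyl and aryl ethers are inert to the hydride.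

Step 9
Reactants: 12 phloroglucinol (benzene-1,3,5-triol)
Product: 13 1,3,5-tris(methoxymethoxy)benzene
Conditions: MOMCl (4 equiv), i-Pr2NEt (5 equiv), CH2Cl2/DMF, 0 °C → rt
Reagents that add atoms: chloromethyl methyl ether, COCCl
Why: Threefold Williamson-type O-alkylation with a hard oxocarbenium-like electrophile under amine base favours O- over C-alkylation of phloroglucinol and gives the ether whose oxygens direct the later lithiation.

Step 10
Reactants: 11 2-[(2R)-2-{2-[(tert-butyldimethylsilyl)oxy]propan-2-yl}-4,5-dimethoxy-2,3-dihydro-1-benzofuran-7-yl]acetaldehyde; 13 1,3,5-tris(methoxymethoxy)benzene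
Product: 16 2-[(2R)-2-{2-[(tert-butyldimethylsilyl)oxy]propan-2-yl}-4,5-dimethoxy-2,3-dihydro-1-benzofuran-7-yl]-1-[2,4,6-tris(methoxymethoxy)phenyl]ethan-1-ol (both carbinol epimers), via aryllithium 14 (not isolated), via aryldichlorocerium 15 (not isolated)
Conditions: 13 (1.6 equiv), n-BuLi (1.5 equiv), THF, 0 °C; CeCl3 (1.6 equiv), −78 °C; then 11, −78 °C; aq. NH4Cl
Reagents that add atoms: none
Why: Directed ortho-lithiation of 13 occurs at a carbon flanked by two methoxymethoxy groups (all three ring C–H are equivalent), and transmetalation to the weakly basic, oxophilic organocerium lets 1,2-addition to the enolisable arylacetaldehyde outrun proton transfer, the new carbinol centre being formed without control and removed by the next oxidation.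

Step 11
Reactants: 16 2-[(2R)-2-{2-[(tert-butyldimethylsilyl)oxy]propan-2-yl}-4,5-dimethoxy-2,3-dihydro-1-benzofuran-7-yl]-1-[2,4,6-tris(methoxymethoxy)phenyl]ethan-1-ol
Product: 17 2-[(2R)-2-{2-[(tert-butyldimethylsilyl)oxy]propan-2-yl}-4,5-dimethoxy-2,3-dihydro-1-benzofuran-7-yl]-1-[2,4,6-tris(methoxymethoxy)phenyl]ethan-1-one
Conditions: Dess–Martin periodinane (1.3 equiv), CH2Cl2, 0 °C → rt
Reagents that add atoms: none
Why: Dess–Martin oxidation converts the hindered benzylic secondary alcohol to the ketone under near-neutral conditions that leave the acetal ethers, the silyl ether and the dihydrofuran stereocentre alone, and both epimers converge on one deoxybenzoin.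

Step 12
Reactants: 17 2-[(2R)-2-{2-[(tert-butyldimethylsilyl)oxy]propan-2-yl}-4,5-dimethoxy-2,3-dihydro-1-benzofuran-7-yl]-1-[2,4,6-tris(methoxymethoxy)phenyl]ethan-1-one
Product: 18 3-(dimethylamino)-2-[(2R)-2-{2-[(tert-butyldimethylsilyl)oxy]propan-2-yl}-4,5-dimethoxy-2,3-dihydro-1-benzofuran-7-yl]-1-[2,4,6-tris(methoxymethoxy)phenyl]prop-2-en-1-one
Conditions: Me2NCH(OMe)2 (5 equiv), toluene, 90 °C
Reagents that add atoms: N,N-dimethylformamide dimethyl acetal, COC(OC)N(C)C
Why: The doubly activated methylene of the deoxybenzoin condenses with the formamide acetal (enaminone formation, the standard one-carbon homologation on the way to isoflavones), installing the carbon that becomes C2 of the pyranone without acid or strong base.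

Step 13
Reactants: 18 3-(dimethylamino)-2-[(2R)-2-{2-[(tert-butyldimethylsilyl)oxy]propan-2-yl}-4,5-dimethoxy-2,3-dihydro-1-benzofuran-7-yl]-1-[2,4,6-tris(methoxymethoxy)phenyl]prop-2-en-1-one
Product: 21 target 5,7-dihydroxy-3-[(2R)-2-(2-hydroxypropan-2-yl)-4,5-dimethoxy-2,3-dihydro-1-benzofuran-7-yl]-4H-chromen-4-one, via trihydroxyphenyl enaminone 19 (not isolated), via silylated isoflavone 20 (not isolated)
Conditions: 3 M HCl in MeOH, 50 °C
Reagents that add atoms: none
Why: Acidic methanolysis strips the three phenolic methoxymethyl ethers, the freed ortho-phenol adds to the protonated enaminone and expels dimethylamine (oxa-Michael addition–elimination closing pyranone ring C), and continued methanolysis cleaves the tertiary silyl ether, the carbinol being shielded from ionisation by the β-oxygen of the dihydrofuran and the stereocentre never being touched.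

## Compound list

1 | homoveratric acid, 2-(3,4-dimethoxyphenyl)acetic acid | COc1ccc(CC(=O)O)cc1OC | starting material
2 | methyl 2-(3,4-dimethoxyphenyl)acetate | COC(=O)Cc1ccc(OC)c(OC)c1 | intermediate
3 | methyl 2-(2-iodo-4,5-dimethoxyphenyl)acetate | COC(=O)Cc1cc(OC)c(OC)cc1I | intermediate
4 | methyl (4R)-2,2-dimethyl-1,3-dioxolane-4-carboxylate | COC(=O)[C@H]1COC(C)(C)O1 | starting material
5 | 2-[(4R)-2,2-dimethyl-1,3-dioxolan-4-yl]propan-2-ol | CC(C)(O)[C@H]1COC(C)(C)O1 | intermediate
6 | tert-butyl({2-[(4R)-2,2-dimethyl-1,3-dioxolan-4-yl]propan-2-yl}oxy)dimethylsilane | CC(C)(O[Si](C)(C)C(C)(C)C)[C@H]1COC(C)(C)O1 | intermediate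
7 | (2R)-3-[(tert-butyldimethylsilyl)oxy]-3-methylbutane-1,2-diol | CC(C)(O[Si](C)(C)C(C)(C)C)[C@H](O)CO | intermediate
8 | (2R)-3-[(tert-butyldimethylsilyl)oxy]-2-hydroxy-3-methylbutyl 4-methylbenzenesulfonate | CC(C)(O[Si](C)(C)C(C)(C)C)[C@H](O)COS(=O)(=O)c1ccc(C)cc1 | intermediate
9 | tert-butyldimethyl({2-[(2R)-oxiran-2-yl]propan-2-yl}oxy)silane | C1[C@H](C(C)(C)O[Si](C)(C)C(C)(C)C)O1 | intermediate
10 | methyl 2-[(2R)-2-{2-[(tert-butyldimethylsilyl)oxy]propan-2-yl}-4,5-dimethoxy-2,3-dihydro-1-benzofuran-7-yl]acetate | COc1cc(CC(=O)OC)c2c(c1OC)C[C@H](C(C)(C)O[Si](C)(C)C(C)(C)C)O2 | intermediate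
11 | 2-[(2R)-2-{2-[(tert-butyldimethylsilyl)oxy]propan-2-yl}-4,5-dimethoxy-2,3-dihydro-1-benzofuran-7-yl]acetaldehyde | COc1cc(CC=O)c2c(c1OC)C[C@H](C(C)(C)O[Si](C)(C)C(C)(C)C)O2 | intermediate
12 | phloroglucinol, benzene-1,3,5-triol | Oc1cc(O)cc(O)c1 | starting material
13 | 1,3,5-tris(methoxymethoxy)benzene | COCOc1cc(OCOC)cc(OCOC)c1 | intermediate
14 | [2,4,6-tris(methoxymethoxy)phenyl]lithium | [Li]c1c(OCOC)cc(OCOC)cc1OCOC | intermediate
15 | dichloro[2,4,6-tris(methoxymethoxy)phenyl]cerium | Cl[Ce](Cl)c1c(OCOC)cc(OCOC)cc1OCOC | intermediate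
16 | 2-[(2R)-2-{2-[(tert-butyldimethylsilyl)oxy]propan-2-yl}-4,5-dimethoxy-2,3-dihydro-1-benzofuran-7-yl]-1-[2,4,6-tris(methoxymethoxy)phenyl]ethan-1-ol, both epimers at the carbinol carbon | COc1cc(CC(O)c3c(OCOC)cc(OCOC)cc3OCOC)c2c(c1OC)C[C@H](C(C)(C)O[Si](C)(C)C(C)(C)C)O2 | intermediate
17 | 2-[(2R)-2-{2-[(tert-butyldimethylsilyl)oxy]propan-2-yl}-4,5-dimethoxy-2,3-dihydro-1-benzofuran-7-yl]-1-[2,4,6-tris(methoxymethoxy)phenyl]ethan-1-one | COc1cc(CC(=O)c3c(OCOC)cc(OCOC)cc3OCOC)c2c(c1OC)C[C@H](C(C)(C)O[Si](C)(C)C(C)(C)C)O2 | intermediate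
18 | 3-(dimethylamino)-2-[(2R)-2-{2-[(tert-butyldimethylsilyl)oxy]propan-2-yl}-4,5-dimethoxy-2,3-dihydro-1-benzofuran-7-yl]-1-[2,4,6-tris(methoxymethoxy)phenyl]prop-2-en-1-one, alkene geometry not defined | COc1cc(C(=CN(C)C)C(=O)c3c(OCOC)cc(OCOC)cc3OCOC)c2c(c1OC)C[C@H](C(C)(C)O[Si](C)(C)C(C)(C)C)O2 | intermediate
19 | 3-(dimethylamino)-2-[(2R)-2-{2-[(tert-butyldimethylsilyl)oxy]propan-2-yl}-4,5-dimethoxy-2,3-dihydro-1-benzofuran-7-yl]-1-(2,4,6-trihydroxyphenyl)prop-2-en-1-one, alkene geometry not defined | COc1cc(C(=CN(C)C)C(=O)c3c(O)cc(O)cc3O)c2c(c1OC)C[C@H](C(C)(C)O[Si](C)(C)C(C)(C)C)O2 | intermediate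
20 | 3-[(2R)-2-{2-[(tert-butyldimethylsilyl)oxy]propan-2-yl}-4,5-dimethoxy-2,3-dihydro-1-benzofuran-7-yl]-5,7-dihydroxy-4H-chromen-4-one | COc1cc(-c2coc3cc(O)cc(O)c3c2=O)c2c(c1OC)C[C@H](C(C)(C)O[Si](C)(C)C(C)(C)C)O2 | intermediate
21 | 5,7-dihydroxy-3-[(2R)-2-(2-hydroxypropan-2-yl)-4,5-dimethoxy-2,3-dihydro-1-benzofuran-7-yl]-4H-chromen-4-one | COc1cc(-c2coc3cc(O)cc(O)c3c2=O)c2c(c1OC)C[C@H](C(C)(C)O)O2 | target

## Step count and risks

Total step count: 13 (steps 1–2 make the iodide, steps 3–6 the epoxide, step 9 the ring A partner).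
Longest linear sequence: 10 steps, from 4 to 21 through steps 3–8 and 10–13.

Steps most likely to fail:

1. Step 7 (key step).
   - What may go wrong: palladation of the one free ortho C–H is slowed by the methoxy group beside it. The aryl palladium intermediate may then be diverted into norbornene-containing adducts, premature ipso termination or hydrodeiodination. The bulky epoxide may also add slowly to the palladacycle, and silyl transfer from the tertiary to the secondary oxygen at the alkoxide stage is a further leak.
   - Fallback: a stepwise assembly of ring D from the same epoxide, setting out from 9 and coming back at 10. Commercial 4-bromo-1,2-dimethoxybenzene is deprotonated between bromine and methoxy with LiN(i-Pr)2 in THF at −78 °C. The aryllithium opens 9 at its CH2 carbon in the presence of BF3·OEt2 to give (2R)-1-(6-bromo-2,3-dimethoxyphenyl)-3-[(tert-butyldimethylsilyl)oxy]-3-methylbutan-2-ol F1. Intramolecular Buchwald–Hartwig etherification (Pd(OAc)2, t-BuXPhos, Cs2CO3, toluene, 80 °C) should close the ring with the C–O bond of the stereocentre intact, giving tert-butyl({2-[(2R)-4,5-dimethoxy-2,3-dihydro-1-benzofuran-2-yl]propan-2-yl}oxy)dimethylsilane F2. Bromination with NBS in MeCN at 0 °C should go to C7, which is ortho to the ring oxygen and para to the 4-methoxy group, giving tert-butyl({2-[(2R)-7-bromo-4,5-dimethoxy-2,3-dihydro-1-benzofuran-2-yl]propan-2-yl}oxy)dimethylsilane F3. Palladium-catalysed coupling of F3 with the Reformatsky reagent BrZnCH2CO2Me (Pd(dba)2, XPhos, THF, 60 °C) then gives 10.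

2. Step 10.
   - What may go wrong: proton transfer from the benzylic α-CH2 of 11 to the organometallic (enolisation) and self-condensation of the sensitive aldehyde. Over-reduction in step 8 would compound this.
   - Fallback: the carbonyl addition is replaced by an acyl cross-coupling, setting out from 10 and coming back at 17, so that 11 and 16 are bypassed. Saponification of 10 (LiOH, THF/H2O, rt) gives 2-[(2R)-2-{2-[(tert-butyldimethylsilyl)oxy]propan-2-yl}-4,5-dimethoxy-2,3-dihydro-1-benzofuran-7-yl]acetic acid F4. Coupling with EtSH (EDC, DMAP, CH2Cl2) gives S-ethyl 2-[(2R)-2-{2-[(tert-butyldimethylsilyl)oxy]propan-2-yl}-4,5-dimethoxy-2,3-dihydro-1-benzofuran-7-yl]ethanethioate F5. Lithiation of 13 (n-BuLi, THF, 0 °C) and addition of ZnCl2 give chloro[2,4,6-tris(methoxymethoxy)phenyl]zinc F6. A Fukuyama coupling of F5 with this weakly basic organozinc (PdCl2(PPh3)2, THF/toluene, rt) should deliver 17 directly.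

3. Step 13.
   - What may go wrong: once unmasked, the tertiary carbinol may ionise in warm acid (dehydration to the isopropenyl compound or ring expansion to a chroman). Desilylation may also lag behind ring closure, so that partly deprotected material persists.
   - Fallback: the endgame is staged so that the carbinol is freed by fluoride and not by acid, setting out from 18 and coming back at 21. Treatment of 18 with NaHSO4·SiO2 in CH2Cl2 at rt should remove only the phenolic methoxymethyl ethers and let the pyranone close, so that silylated isoflavone 20 is isolated with the carbinol still protected. Desilylation with Bu4NF in THF (rt to 50 °C) then gives 21. No compound outside the list is made.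

Further compounds

F1 | step 7 | (2R)-1-(6-bromo-2,3-dimethoxyphenyl)-3-[(tert-butyldimethylsilyl)oxy]-3-methylbutan-2-ol | COc1ccc(Br)c(C[C@H](C(C)(C)O[Si](C)(C)C(C)(C)C)O)c1OC
F2 | step 7 | tert-butyl({2-[(2R)-4,5-dimethoxy-2,3-dihydro-1-benzofuran-2-yl]propan-2-yl}oxy)dimethylsilane | COc1ccc2c(c1OC)C[C@H](C(C)(C)O[Si](C)(C)C(C)(C)C)O2
F3 | step 7 | tert-butyl({2-[(2R)-7-bromo-4,5-dimethoxy-2,3-dihydro-1-benzofuran-2-yl]propan-2-yl}oxy)dimethylsilane | COc1cc(Br)c2c(c1OC)C[C@H](C(C)(C)O[Si](C)(C)C(C)(C)C)O2
F4 | step 10 | 2-[(2R)-2-{2-[(tert-butyldimethylsilyl)oxy]propan-2-yl}-4,5-dimethoxy-2,3-dihydro-1-benzofuran-7-yl]acetic acid | COc1cc(CC(=O)O)c2c(c1OC)C[C@H](C(C)(C)O[Si](C)(C)C(C)(C)C)O2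
F5 | step 10 | S-ethyl 2-[(2R)-2-{2-[(tert-butyldimethylsilyl)oxy]propan-2-yl}-4,5-dimethoxy-2,3-dihydro-1-benzofuran-7-yl]ethanethioate | COc1cc(CC(=O)SCC)c2c(c1OC)C[C@H](C(C)(C)O[Si](C)(C)C(C)(C)C)O2
F6 | step 10 | chloro[2,4,6-tris(methoxymethoxy)phenyl]zinc | Cl[Zn]c1c(OCOC)cc(OCOC)cc1OCOC
F0 | step 13 | none | none
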